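14.1 µM of catalyst is spent for each halving of the substrate in this flask. That figure, the halving toll, tells us whether the next run can keep its charge.

substrate 0.010 M; free catalyst 26 µM

    substrate + free catalyst ⇌ catalyst intermediate (K1 = 97 M⁻¹, k1 = 10000 M⁻¹ min⁻¹)
    catalyst intermediate → free catalyst + product (k2 = 99 min⁻¹)
    free catalyst → spent catalyst (k3 = 0.10 min⁻¹)

- the form that holds most of the catalyst when 50% of the substrate are converted (free catalyst / spent catalyst / catalyst intermediate)
- its share of the catalyst then

We keep the charge of 26 µM if it covers one toll. Here is our own reckoning. In this flask the catalyst intermediate lasts 0.00495 min, while free catalyst lasts 10.0 min against its decay. Since the first time is far shorter than the second, we take the catalyst intermediate as steady and reckon with the free catalyst it leaves: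

c(catalyst intermediate) / c(free catalyst) = c(substrate) / 0.0202 M, the Michaelis constant

catalyst lost per substrate turned = 0.10 min⁻¹ × 0.0202 M / (99 min⁻¹ × c(substrate))

summed over one halving: toll = ln(2) × 0.10 min⁻¹ × 0.0202 M / 99 min⁻¹ = 14.1 µM

Half conversion is one halving. The form holding most of the catalyst is then spent catalyst, at 54.4%, which outweighs the two working forms together. The toll is smaller than the charge, so we leave the charge as it stands.

The forecast says spent catalyst at 54.4%, within 53.5% to 55.5%: “Spent catalyst is the largest form”.

The simulation gives spent catalyst at 54.4% after 10.5 min, beside 36.5% free catalyst and 9.04% catalyst intermediate. The making of catalyst intermediate over its using up, each step taken net, stands at 0.999 after 4.44 min and at 0.999 after 15.0 min. The charge of this flask pays for 1.84 halvings, which by the toll leaves 27.9% of the substrate; the simulation has 28.0% after 150 min.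

Its constants are invented; no experiment stands behind them.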